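## The problem

Monochlorosulochrin 26 is a benzophenone in which two fully differentiated benzene rings meet at a ketone carbon with four ortho neighbours: the methyl ester and the methoxy group of ring A, and the two hydroxyls of ring B. The molecule has no stereocentre, so the task is one of regiochemistry and of forming two hindered aryl–carbonyl bonds. A stereocentre arises only in passing, at the carbon that becomes the ketone, and can be carried as a racemate. Ring A needs its two meta oxygens told apart (methyl ether at C3 beside the ketone, free hydroxyl at C5) with the ester at C1 ortho to the ketone. Ring B needs exactly one chlorine, at C5' next to the C4' methyl; a late electrophilic chlorination would have to stop after one of two equivalent positions and would also be drawn to the phenolic ring A. The sensitive points are the free phenols (oxidants), the ester beside the ketone (pseudo-ester formation, and xanthone closure in hot base once ring B has a free hydroxyl) and the aryl chloride, which rules out reductive deprotection at the end. The feature that opens the route is ring B itself: a resorcinol whose C1' carries the link to ring A between the oxygens at C2' and C6', with hydrogen at C3', methyl at C4' and chlorine at C5'. This is the pattern formed when a vinylketene (supplying C2'–O, C5'–Cl, C4'–CH3 and C3'–H) is joined to an alkynyl ether (supplying C1' and C6'–O). Since both oxygens end as hydroxyls, ring B is locally symmetric about the C1'–C4' axis, so the final pattern does not depend on which oxygen came from which partner.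

## Retrosynthesis

**26 from 25.** The three phenol O–C bonds (one tert-butyl ether on ring B, two methoxymethyl ethers) are cut last and together. All three are acetal or tertiary ethers that fall to acid, whereas the methyl ether, methyl ester and aryl chloride of 26 do not. Benzyl ethers would need hydrogenolysis and were excluded because of the chlorine. The forward step has only to avoid re-alkylation of the electron-rich rings by the tert-butyl cation.

**25 from 24 and 22.** The ester O–CH3 bond and the ketone are traced back through keto acid 24 to phthalide 22, in which the carboxyl oxygen is tied to the carbinol carbon. Against carrying a free ketone, the lactone masks two functions at once, is what an ortho-formyl benzoate gives on nucleophilic addition, and keeps the alkyne of the earlier stage electron-rich. The forward steps need a base-stable oxidation of a hindered benzhydrol carboxylate and a methylation that gives the open ester, not the pseudo-ester.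

**22 from 21.** One O–CH2 bond is cut. The new phenol of ring B has to be capped before the oxidant is used, and a methoxymethyl group leaves in the final acid step without extra cost.

**21 from 11 and 16 (through ketene 17).** Three ring B bonds are cut: C1'–C2', C5'–C6' and C2'–C3'. The neighbouring cuts are the aryl–carbinol bond, which would need a preformed monochloro-orcinol nucleophile, and the aryl–chlorine bond, which means late chlorination. Both leave the placement of a single chlorine to electrophilic selectivity. The chosen cut removes ring B altogether: what remains is alkyne 11 and the five-carbon acid chloride 16, in which chlorine and methyl are already neighbours. The forward reaction must generate 17 from 16, add it to 11 with the ketene carbonyl carbon on the alkyne carbon remote from oxygen, and carry the adduct through ring opening and ring closure.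

**11 from 4 and 7 (through acetylide 9).** The bond between the future ketone carbon and the alkyne is cut, together with the lactone C–O bond. Acetylide addition to an aldehyde sets this carbon at the carbinol level and the ortho ester closes the lactone unaided. Precursor 4 is a simple trisubstituted benzaldehyde, and 9 comes from 7 in the same flask.

**7 from 5.** The enol ether C–O bond is cut; tert-butoxide adds to dichloroacetylene 6 formed in situ from trichloroethylene 5.

**4 from 3, 2 and 1.** Cut in turn are the methyl ether, the methoxymethyl ether and the formyl C–C bond. Starting from the symmetric dihydroxy ester 1, and not from a mono-O-methylated analogue, avoids a formylation that would have to choose between two positions differing only in being para to hydroxyl or to methoxyl. In 1 these positions are equivalent, and in 2 the hydroxyls are told apart by the hydrogen bond from the C3 hydroxyl to the formyl group.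

**16 from 15, 14, 12 and 13.** The acyl chloride and the ester are functional-group changes; the C=C bond of 14 is cut to acetone 12 and chlorophosphonoacetate 13. An olefination that brings the chlorine with it avoids chlorine gas and the decarboxylative loss of halide that threatens β-halo carboxylic acids.

## Roads not taken

**Alternative 1:** The cut is the aryl C–O bond of a seven-membered lactone: the benzophenone is traced to dibenzoxepinedione A1, and A1 to the anthraquinone A2 (6-O-acetyl-2-chloroquestin) by removal of one oxygen. Forward, trifluoroperacetic acid would add to the C10 carbonyl of A2, the one not held in a hydrogen bond, and the ring B carbon would migrate to oxygen (Baeyer–Villiger oxidation). Methanolysis of A1 would then open the lactone to the methyl ester and the C6' phenol and remove the acetate, giving 26 in three operations from A2.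
- Merits: it mirrors the oxidative ring cleavage by which such benzophenones arise in nature, needs no protecting-group end game, and from A2 it is shorter than the chosen route.
- Weak points: A2 is not commercial and needs its own regiocontrolled anthraquinone synthesis, with the chlorine on the less electron-rich ring, which direct halogenation will not deliver. Quinone carbonyls are poor Baeyer–Villiger substrates. The two candidate migrating carbons differ little (neither has an ortho or para oxygen donor), so the sense of insertion rests on the small deactivation by the acetate. The peracid can also hydroxylate the phenolic ring.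
- Comparison: after the tricycle this road is clearly shorter. The chosen plan sets against it that every regiochemical decision is made by construction from acyclic or symmetric precursors, and that its whole length is unlikely to exceed a synthesis of A2 plus three steps.

**Alternative 2:** The cut is at ring A: both carbon substituents at C1 and C2 are removed, leaving an aryne. Forward, CsF would release the aryne from silyl triflate A4. tert-Butyl isocyanide A6 adds at the aryne carbon remote from the methoxy group, the aryl anion next to the methoxy group adds to ring B aldehyde A5, and the alkoxide closes onto the nitrilium carbon to give iminolactone A3 (two C–C bonds, one C–O bond, one five-membered ring).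
- Merits: three components are joined in one step, the aryne distortion by the 3-methoxy group sends the isocyanide to the correct carbon, there is no acid-labile alkynyl ether, and ring B arrives complete.
- Weak points: A4 takes several steps. A5 is a 2,6-dialkoxybenzaldehyde, hindered and electron-rich, so a poor trap for a short-lived aryl anion; protonation and isocyanide oligomerisation would compete. The single chlorine of A5 still depends on an electrophilic chlorination that must stop after one substitution. Hydrolysis of the N-tert-butyl imidate needs aqueous acid that three methoxymethyl ethers may not survive. After hydrolysis the road meets the same lactone opening and carbinol oxidation as steps 11 and 12.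
- Comparison: in convergence this road equals the chosen plan, and in robustness of intermediates it is better. It saves no steps. The chosen plan sets against it that chlorine and methyl are fixed as neighbours in 16, and that the bond to the carbinol carbon is made by a small linear acetylide, not by a hindered aldehyde.

**Alternative 3:** The cut runs through ring B at C3'–C4' and C1'–C6', a formal (3+3) assembly. Forward, TiCl4 would promote attack of the CH2 terminus of bis-silyl dienol ether A8 on the silyloxy-bearing carbon of enoate A9, then acylation of the central carbon of A8 by the ester group. This would give benzophenone A7 with both ring B hydroxyls free. The bromine of A7 would later be turned into the methyl ester by methoxycarbonylation (CO, MeOH, Pd(OAc)2 and a bisphosphine) and the silyl ether removed.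
- Merits: the ketone oxidation level is reached directly, ring B needs no protecting groups, and chlorine and methyl again come from an acyclic piece.
- Weak points: A8 needs a 1,3-diketone on a 2,6-disubstituted aroyl unit. The cyclisation must pair two nucleophilic carbons of A8 with two electrophilic carbons of A9 in one sense only; the reverse pairing gives an isomer in which the methyl and one hydroxyl have changed places, and nothing in the substrates enforces the choice strongly. The ester of ring A arrives last, by carbonylation of an aryl bromide flanked by the ketone in the presence of free phenols.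
- Comparison: this road is better in oxidation-state economy (no lactone opening and oxidation) and in protecting groups. The chosen plan sets against it a cycloaddition whose sense is dictated by the strong polarisation of an alkynyl ether, a ring B whose local symmetry makes even the other closure mode converge on 26, and a ring A ester carbon that is present from the first step.

Key step: step 9

Remark on the chemistry: primed locants refer to ring B of 26. Compounds 10, 11 and 18–23 contain the future ketone carbon as a stereocentre and are carried as racemates (18 as a mixture of diastereomers); the centre is removed in step 11.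

## Route

Step 1
Reactants: 1 methyl 3,5-dihydroxybenzoate
Product: 2 methyl 2-formyl-3,5-dihydroxybenzoate
Conditions: POCl3, DMF, MeCN, 0 °C → rt; then H2O, 50 °C
Reagents that add atoms: N,N-dimethylformamide CN(C)C=O; water O
Why: Vilsmeier–Haack formylation of a resorcinol; the chloroiminium ion should attack C2, para to one hydroxyl and ortho to the other, as with 3,5-dialkoxybenzoates and orcinol, and not the position between the hydroxyls; hydrolysis of the iminium salt gives the aldehyde.

Step 2
Reactants: 2 methyl 2-formyl-3,5-dihydroxybenzoate
Product: 3 methyl 2-formyl-3-hydroxy-5-(methoxymethoxy)benzoate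
Conditions: MOMCl (1.05 equiv), i-Pr2NEt, CH2Cl2, 0 °C
Reagents that add atoms: chloromethyl methyl ether COCCl
Why: Selective O-alkylation: the C3 hydroxyl is held in a hydrogen bond to the formyl oxygen, while the C5 hydroxyl para to the aldehyde is free and more acidic, so one equivalent of MOMCl should react at C5, as with 2,4-dihydroxybenzaldehyde.

Step 3
Reactants: 3 methyl 2-formyl-3-hydroxy-5-(methoxymethoxy)benzoate
Product: 4 methyl 2-formyl-3-methoxy-5-(methoxymethoxy)benzoate
Conditions: MeI, K2CO3, DMF, rt
Reagents that add atoms: iodomethane CI
Why: Williamson methylation of the remaining chelated phenol, which is the only nucleophilic site left.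

Step 4
Reactants: 5 trichloroethylene
Product: 7 (E)-1-tert-butoxy-1,2-dichloroethene, via dichloroacetylene 6 (not isolated)
Conditions: KOtBu, THF, −78 °C → rt
Reagents that add atoms: potassium tert-butoxide CC(C)(C)[O-].[K+]
Why: Elimination of HCl from 5 gives 6, to which tert-butoxide adds; anti protonation by the tert-butanol formed gives the (E)-dichlorovinyl ether, the standard entry to alkynyl ethers from trichloroethylene.

Step 5
Reactants: 7 (E)-1-tert-butoxy-1,2-dichloroethene; 4 methyl 2-formyl-3-methoxy-5-(methoxymethoxy)benzoate
Product: 11 rac-3-(tert-butoxyethynyl)-4-methoxy-6-(methoxymethoxy)isobenzofuran-1(3H)-one, via tert-butoxy(chloro)ethyne 8 (not isolated), via lithium tert-butoxyacetylide 9 (not isolated), via lithium alkoxide 10 (not isolated)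
Conditions: 7, n-BuLi (2.0 equiv per 7), THF, −78 °C; then 4, −78 → 0 °C; aq. NaHCO3; Et3N-deactivated silica
Reagents that add atoms: none
Why: Deprotonation of 7 with loss of LiCl gives 8 and chlorine–lithium exchange gives 9 (standard generation of lithium alkoxyacetylides); 1,2-addition to the aldehyde gives 10, which lactonises onto the ortho methyl ester (5-exo-trig) to give the phthalide. The new stereocentre is formed without control and is erased in step 11; basic work-up protects the acid-labile ynol ether.

Step 6
Reactants: 12 acetone; 13 triethyl 2-chloro-2-phosphonoacetate
Product: 14 ethyl 2-chloro-3-methylbut-2-enoate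
Conditions: NaH, THF, 0 °C → reflux
Reagents that add atoms: none
Why: Horner–Wadsworth–Emmons olefination of a ketone with the sodium salt of the α-chloro phosphonoacetate; acetone is symmetric, so no alkene geometry arises.

Step 7
Reactants: 14 ethyl 2-chloro-3-methylbut-2-enoate
Product: 15 2-chloro-3-methylbut-2-enoic acid
Conditions: LiOH, THF/H2O, rt; then aq. HCl
Reagents that add atoms: lithium hydroxide [Li+].[OH-]
Why: Saponification of the ethyl ester; the vinylic chloride on a fully substituted alkene is inert to hydroxide under these conditions.

Step 8
Reactants: 15 2-chloro-3-methylbut-2-enoic acid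
Product: 16 2-chloro-3-methylbut-2-enoyl chloride
Conditions: (COCl)2, cat. DMF, CH2Cl2, 0 °C → rt
Reagents that add atoms: oxalyl chloride O=C(Cl)C(Cl)=O
Why: Acid chloride formation through the catalytic chloroiminium species; all by-products are gases, so the product can be used after evaporation or distillation.

Step 9
Reactants: 16 2-chloro-3-methylbut-2-enoyl chloride; 11 rac-3-(tert-butoxyethynyl)-4-methoxy-6-(methoxymethoxy)isobenzofuran-1(3H)-one
Product: 21 rac-3-(2-tert-butoxy-3-chloro-6-hydroxy-4-methylphenyl)-4-methoxy-6-(methoxymethoxy)isobenzofuran-1(3H)-one, via chloro(isopropenyl)ketene 17 (not isolated), via cyclobutenone 18 (not isolated), via dienylketene 19 (not isolated), via cyclohexadienone 20 (not isolated)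
Conditions: 11, Et3N, toluene, slow addition of 16 (excess), 0 °C → rt; then 80 °C
Reagents that add atoms: none
Why: Proposed new method: the Danheiser benzannulation is established for vinylketenes released from cyclobutenones or by photochemical Wolff rearrangement, and 1,4-dehydrochlorination of 3-methylbut-2-enoyl chlorides by Et3N is an established source of isopropenylketenes for (2+2) cycloadditions; these are the closest known reaction types, but their union with an α-chloro vinylketene is not documented. Et3N removes a γ-proton of 16 with loss of chloride to give 17, whose ketene carbon is made more electrophilic by the α-chlorine, as in the halo ketenes that add even to unactivated alkynes. The polarised ynol ether 11 attacks that carbon through its carbon remote from oxygen and the chlorine-bearing carbon bonds to the oxygen-bearing alkyne carbon, so the (2+2) cycloaddition gives 18 (C1'–C2' and C5'–C6') at or below room temperature, before 11 can lose isobutene by its retro-ene path. At 80 °C conrotatory four-electron opening of 18 turns the chlorine outward, as donor substituents at the sp3 carbon of cyclobutenones do, which places the isopropenyl group cis to the ketene in 19. Ring B is then closed by thermal disrotatory six-electron electrocyclisation of 19 onto the CH2 terminus (C2'–C3'), and tautomerisation of 20 gives phenol 21. No lasting stereocentre is created: the quaternary carbon of 18 is lost on ring opening and the phthalide carbon stays racemic until step 11. The selectivity needed is regiochemical and is secured by the ynol ether polarisation, which always puts the carbon bearing ring A between the two oxygen-bearing carbons, and by the acid chloride, which fixes chlorine next to methyl; ring opening is reversible, so only the cis dienylketene drains to the arene. Because both oxygens of ring B end as hydroxyls, even a direct six-membered closure of a zwitterionic adduct would lead to the same ring B after step 13.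

Step 10
Reactants: 21 rac-3-(2-tert-butoxy-3-chloro-6-hydroxy-4-methylphenyl)-4-methoxy-6-(methoxymethoxy)isobenzofuran-1(3H)-one
Product: 22 rac-3-[2-tert-butoxy-3-chloro-6-(methoxymethoxy)-4-methylphenyl]-4-methoxy-6-(methoxymethoxy)isobenzofuran-1(3H)-one
Conditions: MOMCl, i-Pr2NEt, CH2Cl2, 0 °C → rt
Reagents that add atoms: chloromethyl methyl ether COCCl
Why: O-alkylation of the only free phenol; it must be capped before the permanganate step, and the amine base is too weak to deprotonate the phthalide C–H.

Step 11
Reactants: 22 rac-3-[2-tert-butoxy-3-chloro-6-(methoxymethoxy)-4-methylphenyl]-4-methoxy-6-(methoxymethoxy)isobenzofuran-1(3H)-one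
Product: 24 2-[2-tert-butoxy-3-chloro-6-(methoxymethoxy)-4-methylbenzoyl]-3-methoxy-5-(methoxymethoxy)benzoic acid, via hydroxy carboxylate 23 (not isolated)
Conditions: KOH, H2O/1,4-dioxane, 80 °C; then KMnO4, 0 °C → rt; cold aq. KHSO4 to pH 4
Reagents that add atoms: potassium hydroxide [K+].[OH-]
Why: Hydroxide opens the lactone to carboxylate 23, which cannot re-close in base, and KMnO4 oxidises the secondary benzylic alkoxide to the diaryl ketone (the classical conversion of 3-arylphthalides into 2-aroylbenzoic acids). All phenols are etherified, the aryl methyl group reacts far more slowly than the carbinol at this temperature, and the only stereocentre disappears.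

Step 12
Reactants: 24 2-[2-tert-butoxy-3-chloro-6-(methoxymethoxy)-4-methylbenzoyl]-3-methoxy-5-(methoxymethoxy)benzoic acid
Product: 25 methyl 2-[2-tert-butoxy-3-chloro-6-(methoxymethoxy)-4-methylbenzoyl]-3-methoxy-5-(methoxymethoxy)benzoate
Conditions: MeI, K2CO3, DMF, rt
Reagents that add atoms: iodomethane CI
Why: SN2 methylation of the carboxylate gives the open methyl ester, whereas acid-catalysed esterification of a 2-aroylbenzoic acid can give the cyclic pseudo-ester.

Step 13
Reactants: 25 methyl 2-[2-tert-butoxy-3-chloro-6-(methoxymethoxy)-4-methylbenzoyl]-3-methoxy-5-(methoxymethoxy)benzoate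
Product: 26 monochlorosulochrin, methyl 2-(3-chloro-2,6-dihydroxy-4-methylbenzoyl)-5-hydroxy-3-methoxybenzoate
Conditions: TFA/CH2Cl2/H2O (10:10:1), 0 °C → rt
Reagents that add atoms: none
Why: Acidolysis: the aryl tert-butyl ether ionises to the tert-butyl cation, which water traps, and both methoxymethyl acetals are hydrolysed; the methyl ester, aryl methyl ether and aryl chloride are stable to TFA.

## Compound list

1 | methyl 3,5-dihydroxybenzoate | COC(=O)c1cc(O)cc(O)c1 | starting material
2 | methyl 2-formyl-3,5-dihydroxybenzoate | COC(=O)c1cc(O)cc(O)c1C=O | intermediate
3 | methyl 2-formyl-3-hydroxy-5-(methoxymethoxy)benzoate | COC(=O)c1cc(OCOC)cc(O)c1C=O | intermediate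
4 | methyl 2-formyl-3-methoxy-5-(methoxymethoxy)benzoate | COC(=O)c1cc(OCOC)cc(OC)c1C=O | intermediate
5 | trichloroethylene | ClC=C(Cl)Cl | starting material
6 | dichloroacetylene (not isolated) | ClC#CCl | intermediate
7 | (E)-1-tert-butoxy-1,2-dichloroethene | Cl/C=C(/Cl)OC(C)(C)C | intermediate
8 | tert-butoxy(chloro)ethyne, 1-tert-butoxy-2-chloroethyne (not isolated) | ClC#COC(C)(C)C | intermediate
9 | lithium tert-butoxyacetylide (not isolated) | [Li]C#COC(C)(C)C | intermediate
10 | lithium alkoxide, racemic methyl 2-[3-tert-butoxy-1-(lithiooxy)prop-2-yn-1-yl]-3-methoxy-5-(methoxymethoxy)benzoate (not isolated) | COC(=O)c1cc(OCOC)cc(OC)c1C(O[Li])C#COC(C)(C)C | intermediate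
11 | rac-3-(tert-butoxyethynyl)-4-methoxy-6-(methoxymethoxy)isobenzofuran-1(3H)-one | O=C1OC(C#COC(C)(C)C)c2c(OC)cc(OCOC)cc12 | intermediate
12 | acetone | CC(C)=O | starting material
13 | triethyl 2-chloro-2-phosphonoacetate, ethyl 2-chloro-2-(diethoxyphosphoryl)acetate (racemic) | CCOC(=O)C(Cl)P(=O)(OCC)OCC | starting material
14 | ethyl 2-chloro-3-methylbut-2-enoate | CCOC(=O)C(Cl)=C(C)C | intermediate
15 | 2-chloro-3-methylbut-2-enoic acid | CC(C)=C(Cl)C(=O)O | intermediate
16 | 2-chloro-3-methylbut-2-enoyl chloride | CC(C)=C(Cl)C(Cl)=O | intermediate
17 | chloro(isopropenyl)ketene, 2-chloro-3-methylbuta-1,3-dien-1-one (not isolated) | C=C(C)C(Cl)=C=O | intermediate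
18 | cyclobutenone, 3-[2-tert-butoxy-3-chloro-4-oxo-3-(prop-1-en-2-yl)cyclobut-1-en-1-yl]-4-methoxy-6-(methoxymethoxy)isobenzofuran-1(3H)-one, racemic diastereomer mixture (not isolated) | O=C1C(C2OC(=O)c3cc(OCOC)cc(OC)c23)=C(OC(C)(C)C)C1(Cl)C(C)=C | intermediate
19 | dienylketene, rac-3-[(3Z)-3-tert-butoxy-4-chloro-5-methyl-1-oxohexa-1,3,5-trien-2-yl]-4-methoxy-6-(methoxymethoxy)isobenzofuran-1(3H)-one (not isolated) | O=C=C(C1OC(=O)c2cc(OCOC)cc(OC)c12)/C(OC(C)(C)C)=C(Cl)\C(C)=C | intermediate
20 | cyclohexadienone, rac-3-(2-tert-butoxy-3-chloro-4-methyl-6-oxocyclohexa-1,3-dien-1-yl)-4-methoxy-6-(methoxymethoxy)isobenzofuran-1(3H)-one (not isolated) | O=C1CC(C)=C(Cl)C(OC(C)(C)C)=C1C1OC(=O)c2cc(OCOC)cc(OC)c12 | intermediate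
21 | rac-3-(2-tert-butoxy-3-chloro-6-hydroxy-4-methylphenyl)-4-methoxy-6-(methoxymethoxy)isobenzofuran-1(3H)-one | O=C1OC(c2c(O)cc(C)c(Cl)c2OC(C)(C)C)c2c(OC)cc(OCOC)cc12 | intermediate
22 | rac-3-[2-tert-butoxy-3-chloro-6-(methoxymethoxy)-4-methylphenyl]-4-methoxy-6-(methoxymethoxy)isobenzofuran-1(3H)-one | O=C1OC(c2c(OCOC)cc(C)c(Cl)c2OC(C)(C)C)c2c(OC)cc(OCOC)cc12 | intermediate
23 | hydroxy carboxylate, racemic potassium 2-{[2-tert-butoxy-3-chloro-6-(methoxymethoxy)-4-methylphenyl](hydroxy)methyl}-3-methoxy-5-(methoxymethoxy)benzoate (not isolated) | [K+].[O-]C(=O)c1cc(OCOC)cc(OC)c1C(O)c1c(OCOC)cc(C)c(Cl)c1OC(C)(C)C | intermediate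
24 | 2-[2-tert-butoxy-3-chloro-6-(methoxymethoxy)-4-methylbenzoyl]-3-methoxy-5-(methoxymethoxy)benzoic acid | OC(=O)c1cc(OCOC)cc(OC)c1C(=O)c1c(OCOC)cc(C)c(Cl)c1OC(C)(C)C | intermediate
25 | methyl 2-[2-tert-butoxy-3-chloro-6-(methoxymethoxy)-4-methylbenzoyl]-3-methoxy-5-(methoxymethoxy)benzoate | COC(=O)c1cc(OCOC)cc(OC)c1C(=O)c1c(OCOC)cc(C)c(Cl)c1OC(C)(C)C | intermediate
26 | monochlorosulochrin, methyl 2-(3-chloro-2,6-dihydroxy-4-methylbenzoyl)-5-hydroxy-3-methoxybenzoate | COC(=O)c1cc(O)cc(OC)c1C(=O)c1c(O)cc(C)c(Cl)c1O | target

## Step count and risks

Total: 13 steps. Longest linear sequence: 9 steps (1, 2, 3, 5, 9, 10, 11, 12, 13). The branches are step 4 (one step, joining at step 5) and steps 6–8 (three steps, joining at step 9).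

**Step 9 (key step, carries the label).** The most likely failure is consumption of ketene 17 by dimerisation or amine-induced oligomerisation before it meets the ynol ether. If the cycloaddition is slow, 11 may lose isobutene by the retro-ene path on warming, and surplus ketene may acylate the new phenol. Fallback by known chemistry, setting out from 11 and returning at 21: the ring is closed by the photochemical variant of the same benzannulation and the chlorine is added afterwards. Commercial 3-methylbut-3-en-2-one is trifluoroacetylated (LiN(SiMe3)2, 2,2,2-trifluoroethyl trifluoroacetate, THF, −78 °C) to 1,1,1-trifluoro-5-methylhex-5-ene-2,4-dione F1. Diazo transfer with methanesulfonyl azide and Et3N in wet MeCN, with loss of the trifluoroacetyl group, gives 1-diazo-3-methylbut-3-en-2-one F2. Irradiation of F2 with 11 in CH2Cl2 at room temperature triggers Wolff rearrangement to isopropenylketene F3, which adds to the ynol ether at a temperature the tert-butyl ether tolerates. Brief warming to 80 °C completes ring opening and closure to rac-3-(2-tert-butoxy-6-hydroxy-4-methylphenyl)-4-methoxy-6-(methoxymethoxy)isobenzofuran-1(3H)-one F4. Chlorination of F4 with N-chlorosuccinimide in MeCN should occur para to the free hydroxyl, between the methyl and tert-butoxy groups, as 3,5-disubstituted phenols are chlorinated, and gives 21. The position ortho to the hydroxyl is the competing site, so isomer separation may be needed.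

**Step 5.** The most likely failure is loss of the ynol ether during isolation, by acid-triggered ionisation of the lactone C–O bond or by hydration of the alkyne (a Meyer–Schuster-type process). The carbon concerned is benzylic, para to an alkoxy group and propargylic to an alkoxyalkyne. Fallback, setting out from 7 and returning at 22: the fragile propargylic lactone is avoided by building ring B on the parent alkyne and joining the rings afterwards. This presupposes that the cycloaddition chemistry of step 9 works. Acetylide 9, made from 7 as in step 5, is protonated with water to tert-butoxyethyne F5. F5 is taken through the conditions of step 9 with 16 and Et3N to give 3-tert-butoxy-4-chloro-5-methylphenol F6. MOMCl and i-Pr2NEt give 1-tert-butoxy-2-chloro-5-(methoxymethoxy)-3-methylbenzene F7. Directed ortho-lithiation with n-BuLi in THF at 0 °C should occur between the two ether oxygens to give [2-tert-butoxy-3-chloro-6-(methoxymethoxy)-4-methylphenyl]lithium F8. Addition of F8 to aldehyde 4, with lactonisation of the alkoxide, delivers 22 directly.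

**Step 11.** The most likely failure is incomplete oxidation of the benzhydrol, which has four ortho substituents and re-closes to 22 on acidification, or over-oxidation at the aryl methyl group if the reaction is forced. Fallback, setting out from 22 and returning at 24: the oxidation is done on neutral intermediates. LiAlH4 in THF at 0 °C reduces the lactone to rac-[2-tert-butoxy-3-chloro-6-(methoxymethoxy)-4-methylphenyl][2-(hydroxymethyl)-6-methoxy-4-(methoxymethoxy)phenyl]methanol F9. Swern oxidation of both hydroxyls, with excess reagent so that no lactol can form, gives 2-[2-tert-butoxy-3-chloro-6-(methoxymethoxy)-4-methylbenzoyl]-3-methoxy-5-(methoxymethoxy)benzaldehyde F10. Pinnick oxidation (NaClO2, NaH2PO4, 2-methylbut-2-ene, t-BuOH/H2O) converts the aldehyde into acid 24.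

**Step 1.** The most likely failure is formylation at C4 between the two hydroxyls, or O-formylation, since the free resorcinol is less biased toward C2 than its dialkyl ethers. Fallback, setting out from 1 and returning at 2: the regiochemistry is enforced with ethers that are removed afterwards. MeI and K2CO3 in DMF convert 1 into methyl 3,5-dimethoxybenzoate F11. Vilsmeier–Haack formylation, well behaved for this substrate class, gives methyl 2-formyl-3,5-dimethoxybenzoate F12. BBr3 in CH2Cl2 (−78 → 0 °C) should cleave both aryl methyl ethers, the one ortho to the formyl group first, while the methyl ester reacts more slowly, to give 2.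

## Further compounds

F1 | step 9 | 1,1,1-trifluoro-5-methylhex-5-ene-2,4-dione | CC(=C)C(=O)CC(=O)C(F)(F)F
F2 | step 9 | 1-diazo-3-methylbut-3-en-2-one | CC(=C)C(=O)C=[N+]=[N-]
F3 | step 9 | isopropenylketene, 3-methylbuta-1,3-dien-1-one | CC(=C)C=C=O
F4 | step 9 | rac-3-(2-tert-butoxy-6-hydroxy-4-methylphenyl)-4-methoxy-6-(methoxymethoxy)isobenzofuran-1(3H)-one | O=C1OC(c2c(O)cc(C)cc2OC(C)(C)C)c2c(OC)cc(OCOC)cc12
F5 | step 5 | tert-butoxyethyne | C#COC(C)(C)C
F6 | step 5 | 3-tert-butoxy-4-chloro-5-methylphenol | Cc1cc(O)cc(OC(C)(C)C)c1Cl
F7 | step 5 | 1-tert-butoxy-2-chloro-5-(methoxymethoxy)-3-methylbenzene | COCOc1cc(C)c(Cl)c(OC(C)(C)C)c1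
F8 | step 5 | [2-tert-butoxy-3-chloro-6-(methoxymethoxy)-4-methylphenyl]lithium | [Li]c1c(OCOC)cc(C)c(Cl)c1OC(C)(C)C
F9 | step 11 | rac-[2-tert-butoxy-3-chloro-6-(methoxymethoxy)-4-methylphenyl][2-(hydroxymethyl)-6-methoxy-4-(methoxymethoxy)phenyl]methanol | OCc1cc(OCOC)cc(OC)c1C(O)c1c(OCOC)cc(C)c(Cl)c1OC(C)(C)C
F10 | step 11 | 2-[2-tert-butoxy-3-chloro-6-(methoxymethoxy)-4-methylbenzoyl]-3-methoxy-5-(methoxymethoxy)benzaldehyde | O=Cc1cc(OCOC)cc(OC)c1C(=O)c1c(OCOC)cc(C)c(Cl)c1OC(C)(C)C
F11 | step 1 | methyl 3,5-dimethoxybenzoate | COC(=O)c1cc(OC)cc(OC)c1
F12 | step 1 | methyl 2-formyl-3,5-dimethoxybenzoate | COC(=O)c1cc(OC)cc(OC)c1C=O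
A1 | alternative 1 | 2-chloro-1-hydroxy-10-methoxy-3-methyl-6,11-dioxo-6,11-dihydrodibenzo[b,e]oxepin-8-yl acetate | CC(=O)Oc1cc(OC)c2C(=O)c3c(O)c(Cl)c(C)cc3OC(=O)c2c1
A2 | alternative 1 | 6-O-acetyl-2-chloroquestin, 6-acetoxy-2-chloro-1-hydroxy-8-methoxy-3-methylanthracene-9,10-dione | CC(=O)Oc1cc(OC)c2C(=O)c3c(O)c(Cl)c(C)cc3C(=O)c2c1
A3 | alternative 2 | rac-N-tert-butyl-3-[3-chloro-2,6-bis(methoxymethoxy)-4-methylphenyl]-4-methoxy-6-(methoxymethoxy)isobenzofuran-1(3H)-imine | CC(C)(C)N=C1OC(c2c(OCOC)cc(C)c(Cl)c2OCOC)c2c(OC)cc(OCOC)cc12
A4 | alternative 2 | 3-methoxy-5-(methoxymethoxy)-2-(trimethylsilyl)phenyl trifluoromethanesulfonate | COCOc1cc(OC)c([Si](C)(C)C)c(OS(=O)(=O)C(F)(F)F)c1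
A5 | alternative 2 | 3-chloro-2,6-bis(methoxymethoxy)-4-methylbenzaldehyde | COCOc1cc(C)c(Cl)c(OCOC)c1C=O
A6 | alternative 2 | tert-butyl isocyanide | CC(C)(C)[N+]#[C-]
A7 | alternative 3 | [2-bromo-6-methoxy-4-(triisopropylsilyloxy)phenyl](3-chloro-2,6-dihydroxy-4-methylphenyl)methanone | COc1cc(O[Si](C(C)C)(C(C)C)C(C)C)cc(Br)c1C(=O)c1c(O)cc(C)c(Cl)c1O
A8 | alternative 3 | 1-[2-bromo-6-methoxy-4-(triisopropylsilyloxy)phenyl]-1,3-bis(trimethylsilyloxy)buta-1,3-diene (enol ether geometry not specified) | C=C(O[Si](C)(C)C)C=C(O[Si](C)(C)C)c1c(Br)cc(O[Si](C(C)C)(C(C)C)C(C)C)cc1OC
A9 | alternative 3 | methyl 2-chloro-3-(trimethylsilyloxy)but-2-enoate (geometry not specified) | COC(=O)C(Cl)=C(C)O[Si](C)(C)C
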